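**Assumptions.** The target is taken exactly as drawn: (5R,6R)‑cis lactone, (2S,3S)‑epoxide, (6S) acyl chain, 2E,4E diene. A one‑pot sequence counts as one step. Catalyst antipodes are named from the usual sense rules: (−)‑(NMI)2ZrCl2 gives (R)‑2‑methylalkan‑1‑ols, the D‑fructose Shi ketone gives (R,R)‑epoxides from E‑trisubstituted alkenes, (−)‑MIB gives si‑face transfer, and (S)‑BINAP‑Rh adds to the same face as with cyclopentenone. If a sense proves opposite, the antipode is used.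

## Retrosynthetic overview

1. Target ⇒ desilylation ⇐ Yamaguchi ester bond between the cis‑5‑hydroxy‑5,6‑dihydropyran‑2‑one and a bis‑TBS (2E,4E,6S)‑dienoic acid.
2. Hydroxy‑lactone ⇐ Ru‑catalysed redox isomerisation (new) of a 6‑hydroxy‑2H‑pyran‑3(6H)‑one ⇐ Achmatowicz ring expansion (furan five‑ring → six‑ring) of an (R)‑2‑furyl carbinol.
3. Furyl carbinol ⇐ furan + epoxy aldehyde ⇐ Shi epoxidation and oxidation of a syn‑2,4‑dimethyl alcohol ⇐ two Zr‑catalysed carboaluminations of (E)‑4‑methylhexa‑1,4‑diene ⇐ (E)‑2‑bromobut‑2‑ene + allyl bromide.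
4. Dienoic acid ⇐ HWE on an E‑2‑methyl‑enal ⇐ SeO2 oxidation of an isobutenyl group ⇐ LiAlH4 / TBS ⇐ Rh‑catalysed asymmetric 1,4‑addition of 2‑methylpropenylboronic acid to furan‑2(5H)‑one.
5. Ring order: oxirane first (step 4), then the six‑membered ring by expansion of the furan (step 7), turned into the lactone in step 8.

## Route

Step 1
Reactants: 1 (E)‑2‑bromobut‑2‑ene; 2 allyl bromide
Product: 4 (E)‑4‑methylhexa‑1,4‑diene, via (Z)‑but‑2‑en‑2‑yllithium 3 (not isolated)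
Conditions: t‑BuLi (2.0 equiv), Et2O, −78 °C; then 2, CuI (5 mol%), −78 → 0 °C; distil
Reagents that add atoms: none
Why: Br/Li exchange on an alkenyl bromide is stereoretentive and the alkenyllithium is allylated (Cu‑assisted SN2 alkylation), so the E‑trisubstituted alkene that later becomes the trans‑epoxide is fixed here.

Step 2
Reactants: 4 (E)‑4‑methylhexa‑1,4‑diene; 5 vinyl bromide
Product: 8 (R,E)‑4,6‑dimethylocta‑1,6‑diene, via alkyl(dimethyl)alane 6 (not isolated), via alkylzinc triflate 7 (not isolated)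
Conditions: Me3Al, (+)‑(NMI)2ZrCl2 (4 mol%), MAO, CH2Cl2, 0 °C → rt; evaporate; Zn(OTf)2, DMF, 70 °C; Pd(DPEphos)Cl2 (3 mol%), DIBAL‑H (6 mol%), 5, DMF, rt
Reagents that add atoms: trimethylaluminium, C[Al](C)C
Why: Zr‑catalysed asymmetric carboalumination (ZACA) methylaluminates only the monosubstituted alkene, the chiral zirconocene choosing the alkene face and so setting the first methyl stereocentre, and the alkyl group is then vinylated by Al→Zn transmetalation and Negishi coupling.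

Step 3
Reactants: 8 (R,E)‑4,6‑dimethylocta‑1,6‑diene
Product: 10 (2S,4R,E)‑2,4,6‑trimethyloct‑6‑en‑1‑ol, via alkyl(dimethyl)alane 9 (not isolated)
Conditions: Me3Al, (+)‑(NMI)2ZrCl2 (4 mol%), MAO, CH2Cl2, 0 °C → rt; then O2, 0 °C; aq. HCl; chromatography
Reagents that add atoms: trimethylaluminium, C[Al](C)C; dioxygen, O=O
Why: a second ZACA with the same catalyst antipode selects the same face (isotactic, hence the syn‑1,3‑dimethyl pair) and sets C2, the C–Al bond is oxidised with retention, and removing the minor anti diastereomer by chromatography raises the ee of 10 statistically.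

Step 4
Reactants: 10 (2S,4R,E)‑2,4,6‑trimethyloct‑6‑en‑1‑ol
Product: 11 (2S,4R)‑5‑[(2S,3S)‑2,3‑dimethyloxiran‑2‑yl]‑2,4‑dimethylpentan‑1‑ol
Conditions: ent‑Shi ketone (L‑fructose‑derived, 30 mol%), Oxone, K2CO3, Bu4NHSO4, MeCN/DMM/aq. borate–EDTA buffer (pH 10.5), 0 °C
Reagents that add atoms: potassium peroxymonosulfate (Oxone), [K+].[O-]S(=O)(=O)OO
Why: Shi asymmetric epoxidation: the chiral dioxirane attacks the E‑trisubstituted alkene through the spiro transition state, the ent‑ketone giving the (2S,3S)‑epoxide by reagent control; it is done here because a furan would not survive the dioxirane.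

Step 5
Reactants: 11 (2S,4R)‑5‑[(2S,3S)‑2,3‑dimethyloxiran‑2‑yl]‑2,4‑dimethylpentan‑1‑ol
Product: 12 (2S,4R)‑5‑[(2S,3S)‑2,3‑dimethyloxiran‑2‑yl]‑2,4‑dimethylpentanal
Conditions: Dess–Martin periodinane, NaHCO3, CH2Cl2, 0 °C → rt
Reagents that add atoms: none
Why: buffered Dess–Martin oxidation gives the aldehyde without opening the epoxide or epimerising the α‑methyl centre.

Step 6
Reactants: 12 (2S,4R)‑5‑[(2S,3S)‑2,3‑dimethyloxiran‑2‑yl]‑2,4‑dimethylpentanal; 13 furan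
Product: 16 (1R,2S,4R)‑5‑[(2S,3S)‑2,3‑dimethyloxiran‑2‑yl]‑1‑(furan‑2‑yl)‑2,4‑dimethylpentan‑1‑ol, via 2‑furyllithium 14 (not isolated), via ethyl(2‑furyl)zinc 15 (not isolated)
Conditions: 13, n‑BuLi, THF, 0 °C; EtZnCl (Et2Zn + ZnCl2), TEEDA; (−)‑MIB (10 mol%), 12, toluene/hexanes, 0 °C; H2O
Reagents that add atoms: none
Why: amino‑alcohol‑catalysed asymmetric heteroaryl‑zinc addition to an aldehyde: the (−)‑MIB–zinc catalyst delivers the furyl group to the si face, which is also the Felkin face of the (S)‑α‑methyl aldehyde (matched), setting the (1R) carbinol with the 1,2‑syn relationship.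

Step 7
Reactants: 16 (1R,2S,4R)‑5‑[(2S,3S)‑2,3‑dimethyloxiran‑2‑yl]‑1‑(furan‑2‑yl)‑2,4‑dimethylpentan‑1‑ol
Product: 18 (2R)‑2‑{(2S,4R)‑5‑[(2S,3S)‑2,3‑dimethyloxiran‑2‑yl]‑4‑methylpentan‑2‑yl}‑6‑hydroxy‑2H‑pyran‑3(6H)‑one (anomer mixture), via ring‑opened (Z)‑enedione 17 (not isolated)
Conditions: NBS (1.05 equiv), NaHCO3, NaOAc, THF/H2O 4:1, 0 °C
Reagents that add atoms: water, O
Why: Achmatowicz rearrangement: bromonium‑induced oxidative opening of the furan to the Z‑enedione and closure of the carbinol oxygen onto the aldehyde expands the five‑membered ring to the pyranone; the carbinol centre is not touched and the buffered medium spares the epoxide.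

Step 8
Reactants: 18 (2R)‑2‑{(2S,4R)‑5‑[(2S,3S)‑2,3‑dimethyloxiran‑2‑yl]‑4‑methylpentan‑2‑yl}‑6‑hydroxy‑2H‑pyran‑3(6H)‑one
Product: 20 (5R,6R)‑6‑{(2S,4R)‑5‑[(2S,3S)‑2,3‑dimethyloxiran‑2‑yl]‑4‑methylpentan‑2‑yl}‑5‑hydroxy‑5,6‑dihydro‑2H‑pyran‑2‑one, via keto‑lactone 19 (not isolated)
Conditions: Ru(p‑cymene)[(S,S)‑TsDPEN–H] (16‑electron amido complex, 3 mol%), CH2Cl2, 25 °C, Ar; no base, no added H‑donor; stop at full conversion
Reagents that add atoms: none
Why: Proposed new method: a catalytic internal redox isomerisation in which the 16‑electron Ru amide dehydrogenates the hydridic lactol C–H/O–H to the lactone (irreversible, giving Ru–H/N–H and keto‑lactone 19) and the Ru hydride returns H−/H+ 1,2 to the ring ketone through the outer‑sphere six‑membered transition state, anti to the C6 branch and in the sense set by the (S,S) ligand (assigned by analogy with aryl and alkynyl ketones), so the cis‑(5R) alcohol is formed with no base present to epimerise C6 or open the epoxide; the closest known reaction types are Noyori‑type asymmetric transfer hydrogenation of ketones, transfer‑dehydrogenative oxidation of lactols to lactones, and the Ir‑catalysed redox isomerisation of Achmatowicz pyranones that delivers the hydride 1,4 to give saturated keto‑lactones, whereas this 1,2‑selective, stereo‑defining version has not been shown.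

Step 9
Reactants: 21 furan‑2(5H)‑one; 22 (2‑methylprop‑1‑en‑1‑yl)boronic acid
Product: 23 (S)‑4‑(2‑methylprop‑1‑en‑1‑yl)dihydrofuran‑2(3H)‑one
Conditions: [Rh(OH)((S)‑BINAP)]2 (1.5 mol%), 22 (2.5 equiv), 1,4‑dioxane/H2O 10:1, 40 °C
Reagents that add atoms: none
Why: Hayashi–Miyaura Rh‑catalysed asymmetric 1,4‑addition: the alkenyl–Rh((S)‑BINAP) species inserts the butenolide on one enantioface and the oxa‑π‑allyl is hydrolysed, setting the (S) centre that carries both future hydroxyl arms.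

Step 10
Reactants: 23 (S)‑4‑(2‑methylprop‑1‑en‑1‑yl)dihydrofuran‑2(3H)‑one
Product: 24 (S)‑2‑(2‑methylprop‑1‑en‑1‑yl)butane‑1,4‑diol
Conditions: LiAlH4, THF, 0 °C → rt; Fieser work‑up
Reagents that add atoms: none
Why: hydride reduction of the lactone gives the 1,4‑diol; the stereocentre is not acidic in the product and the alkene is inert.

Step 11
Reactants: 24 (S)‑2‑(2‑methylprop‑1‑en‑1‑yl)butane‑1,4‑diol
Product: 25 (S)‑1,4‑bis[(tert‑butyldimethylsilyl)oxy]‑2‑(2‑methylprop‑1‑en‑1‑yl)butane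
Conditions: TBSCl (2.3 equiv), imidazole, DMF, rt
Reagents that add atoms: tert‑butyldimethylsilyl chloride, CC(C)(C)[Si](C)(C)Cl
Why: standard silylation of two primary alcohols, needed so that only the lactone alcohol is acylated in step 14.

Step 12
Reactants: 25 (S)‑1,4‑bis[(tert‑butyldimethylsilyl)oxy]‑2‑(2‑methylprop‑1‑en‑1‑yl)butane
Product: 26 (S,E)‑6‑[(tert‑butyldimethylsilyl)oxy]‑4‑{[(tert‑butyldimethylsilyl)oxy]methyl}‑2‑methylhex‑2‑enal
Conditions: SeO2 (1.3 equiv), pyridine (2 equiv), 1,4‑dioxane, 80 °C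
Reagents that add atoms: selenium dioxide, O=[Se]=O
Why: Riley (SeO2) allylic oxidation attacks the more substituted alkene terminus at its E‑methyl group, giving the E‑enal and fixing the 4E geometry of the acid; the tertiary allylic C–H on the other side is not oxidised.

Step 13
Reactants: 26 (S,E)‑6‑[(tert‑butyldimethylsilyl)oxy]‑4‑{[(tert‑butyldimethylsilyl)oxy]methyl}‑2‑methylhex‑2‑enal
Product: 27 (2E,4E,6S)‑8‑[(tert‑butyldimethylsilyl)oxy]‑6‑{[(tert‑butyldimethylsilyl)oxy]methyl}‑4‑methylocta‑2,4‑dienoic acid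
Conditions: (EtO)2P(O)CH2CO2H, n‑BuLi (2.0 equiv), THF, −78 °C; then 26, −78 → 0 °C; dil. HCl (pH 3), 0 °C
Reagents that add atoms: diethylphosphonoacetic acid, OC(=O)CP(=O)(OCC)OCC
Why: Horner–Wadsworth–Emmons olefination with the phosphonoacetic acid dianion gives the 2E acid directly, and because no amine is present the γ‑stereocentre of the enal cannot epimerise through a dienamine.

Step 14
Reactants: 20 (5R,6R)‑6‑{(2S,4R)‑5‑[(2S,3S)‑2,3‑dimethyloxiran‑2‑yl]‑4‑methylpentan‑2‑yl}‑5‑hydroxy‑5,6‑dihydro‑2H‑pyran‑2‑one; 27 (2E,4E,6S)‑8‑[(tert‑butyldimethylsilyl)oxy]‑6‑{[(tert‑butyldimethylsilyl)oxy]methyl}‑4‑methylocta‑2,4‑dienoic acid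
Product: 29 (2R,3R)‑2‑{(2S,4R)‑5‑[(2S,3S)‑2,3‑dimethyloxiran‑2‑yl]‑4‑methylpentan‑2‑yl}‑6‑oxo‑3,6‑dihydro‑2H‑pyran‑3‑yl (2E,4E,6S)‑8‑[(tert‑butyldimethylsilyl)oxy]‑6‑{[(tert‑butyldimethylsilyl)oxy]methyl}‑4‑methylocta‑2,4‑dienoate, via Yamaguchi mixed anhydride 28 (not isolated)
Conditions: 27, 2,4,6‑Cl3C6H2COCl, Et3N, THF, 0 °C → rt; then 20, DMAP, toluene, rt
Reagents that add atoms: none
Why: Yamaguchi esterification acylates the secondary allylic alcohol with retention at C5 under conditions mild enough for the epoxide and the unsaturated lactone.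

Step 15
Reactants: 29 bis‑TBS ester
Product: 30 (2R,3R)‑2‑{(2S,4R)‑5‑[(2S,3S)‑2,3‑dimethyloxiran‑2‑yl]‑4‑methylpentan‑2‑yl}‑6‑oxo‑3,6‑dihydro‑2H‑pyran‑3‑yl (2E,4E,6S)‑8‑hydroxy‑6‑(hydroxymethyl)‑4‑methylocta‑2,4‑dienoate (target)
Conditions: HF·pyridine, excess pyridine, THF, 0 °C → rt
Reagents that add atoms: none
Why: pyridine‑buffered HF cleaves the two primary TBS ethers without base (no acyloxy elimination) and is tolerated by trisubstituted epoxides.

## Compound list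

1 | (E)‑2‑bromobut‑2‑ene | C/C=C(\C)Br | starting material
2 | allyl bromide | C=CCBr | starting material
3 | (Z)‑but‑2‑en‑2‑yllithium | C/C=C(\C)[Li] | intermediate (not isolated)
4 | (E)‑4‑methylhexa‑1,4‑diene | C=CC/C(C)=C/C | intermediate
5 | vinyl bromide | C=CBr | starting material
6 | [(2S,4E)‑2,4‑dimethylhex‑4‑en‑1‑yl]dimethylalane | C[Al](C)C[C@@H](C)C/C(C)=C/C | intermediate (not isolated)
7 | [(2S,4E)‑2,4‑dimethylhex‑4‑en‑1‑yl]zinc trifluoromethanesulfonate | FC(F)(F)S(=O)(=O)O[Zn]C[C@@H](C)C/C(C)=C/C | intermediate (not isolated)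
8 | (R,E)‑4,6‑dimethylocta‑1,6‑diene | C=CC[C@@H](C)C/C(C)=C/C | intermediate
9 | dimethyl[(2S,4R,6E)‑2,4,6‑trimethyloct‑6‑en‑1‑yl]alane | C[Al](C)C[C@@H](C)C[C@@H](C)C/C(C)=C/C | intermediate (not isolated)
10 | (2S,4R,E)‑2,4,6‑trimethyloct‑6‑en‑1‑ol | OC[C@@H](C)C[C@@H](C)C/C(C)=C/C | intermediate
11 | (2S,4R)‑5‑[(2S,3S)‑2,3‑dimethyloxiran‑2‑yl]‑2,4‑dimethylpentan‑1‑ol | OC[C@@H](C)C[C@@H](C)C[C@]1(C)O[C@H]1C | intermediate
12 | (2S,4R)‑5‑[(2S,3S)‑2,3‑dimethyloxiran‑2‑yl]‑2,4‑dimethylpentanal | O=C[C@@H](C)C[C@@H](C)C[C@]1(C)O[C@H]1C | intermediate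
13 | furan | c1ccoc1 | starting material
14 | 2‑furyllithium | [Li]c1ccco1 | intermediate (not isolated)
15 | ethyl(2‑furyl)zinc | CC[Zn]c1ccco1 | intermediate (not isolated)
16 | (1R,2S,4R)‑5‑[(2S,3S)‑2,3‑dimethyloxiran‑2‑yl]‑1‑(furan‑2‑yl)‑2,4‑dimethylpentan‑1‑ol | O[C@@H](c1ccco1)[C@@H](C)C[C@@H](C)C[C@]1(C)O[C@H]1C | intermediate
17 | (2Z,5R,6S,8R)‑9‑[(2S,3S)‑2,3‑dimethyloxiran‑2‑yl]‑5‑hydroxy‑6,8‑dimethyl‑4‑oxonon‑2‑enal | O[C@@H](C(=O)/C=C\C=O)[C@@H](C)C[C@@H](C)C[C@]1(C)O[C@H]1C | intermediate (not isolated)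
18 | (2R)‑2‑{(2S,4R)‑5‑[(2S,3S)‑2,3‑dimethyloxiran‑2‑yl]‑4‑methylpentan‑2‑yl}‑6‑hydroxy‑2H‑pyran‑3(6H)‑one (anomer mixture) | O=C1C=CC(O)O[C@@H]1[C@@H](C)C[C@@H](C)C[C@]1(C)O[C@H]1C | intermediate
19 | (R)‑6‑{(2S,4R)‑5‑[(2S,3S)‑2,3‑dimethyloxiran‑2‑yl]‑4‑methylpentan‑2‑yl}‑2H‑pyran‑2,5(6H)‑dione | O=C1C=CC(=O)O[C@@H]1[C@@H](C)C[C@@H](C)C[C@]1(C)O[C@H]1C | intermediate (not isolated)
20 | (5R,6R)‑6‑{(2S,4R)‑5‑[(2S,3S)‑2,3‑dimethyloxiran‑2‑yl]‑4‑methylpentan‑2‑yl}‑5‑hydroxy‑5,6‑dihydro‑2H‑pyran‑2‑one | O[C@@H]1C=CC(=O)O[C@@H]1[C@@H](C)C[C@@H](C)C[C@]1(C)O[C@H]1C | intermediate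
21 | furan‑2(5H)‑one | O=C1OCC=C1 | starting material
22 | (2‑methylprop‑1‑en‑1‑yl)boronic acid | CC(C)=CB(O)O | starting material
23 | (S)‑4‑(2‑methylprop‑1‑en‑1‑yl)dihydrofuran‑2(3H)‑one | CC(C)=C[C@@H]1CC(=O)OC1 | intermediate
24 | (S)‑2‑(2‑methylprop‑1‑en‑1‑yl)butane‑1,4‑diol | CC(C)=C[C@@H](CO)CCO | intermediate
25 | (S)‑1,4‑bis[(tert‑butyldimethylsilyl)oxy]‑2‑(2‑methylprop‑1‑en‑1‑yl)butane | CC(C)=C[C@@H](CO[Si](C)(C)C(C)(C)C)CCO[Si](C)(C)C(C)(C)C | intermediate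
26 | (S,E)‑6‑[(tert‑butyldimethylsilyl)oxy]‑4‑{[(tert‑butyldimethylsilyl)oxy]methyl}‑2‑methylhex‑2‑enal | CC(/C=O)=C\[C@@H](CO[Si](C)(C)C(C)(C)C)CCO[Si](C)(C)C(C)(C)C | intermediate
27 | (2E,4E,6S)‑8‑[(tert‑butyldimethylsilyl)oxy]‑6‑{[(tert‑butyldimethylsilyl)oxy]methyl}‑4‑methylocta‑2,4‑dienoic acid | CC(/C=C/C(=O)O)=C\[C@@H](CO[Si](C)(C)C(C)(C)C)CCO[Si](C)(C)C(C)(C)C | intermediate
28 | mixed anhydride of 27 with 2,4,6‑trichlorobenzoic acid | CC(/C=C/C(=O)OC(=O)c1c(Cl)cc(Cl)cc1Cl)=C\[C@@H](CO[Si](C)(C)C(C)(C)C)CCO[Si](C)(C)C(C)(C)C | intermediate (not isolated)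
29 | bis‑TBS ether of the target (ester of 20 with 27) | CC(/C=C/C(=O)O[C@@H]1C=CC(=O)O[C@@H]1[C@@H](C)C[C@@H](C)C[C@]1(C)O[C@H]1C)=C\[C@@H](CO[Si](C)(C)C(C)(C)C)CCO[Si](C)(C)C(C)(C)C | intermediate
30 | (2R,3R)‑2‑{(2S,4R)‑5‑[(2S,3S)‑2,3‑dimethyloxiran‑2‑yl]‑4‑methylpentan‑2‑yl}‑6‑oxo‑3,6‑dihydro‑2H‑pyran‑3‑yl (2E,4E,6S)‑8‑hydroxy‑6‑(hydroxymethyl)‑4‑methylocta‑2,4‑dienoate | CC(/C=C/C(=O)O[C@@H]1C=CC(=O)O[C@@H]1[C@@H](C)C[C@@H](C)C[C@]1(C)O[C@H]1C)=C\[C@@H](CO)CCO | target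

## Count and risks

Total steps: 15. Longest linear sequence: 10 (steps 1–8, 14, 15); the acid arm is steps 9–13.

**Step 8 (the proposed new step).** The risks are 1,4‑ instead of 1,2‑hydride delivery to the ene‑dione, and erosion of the cis ratio if the product alcohol is re‑oxidised on long standing. The fallback uses known chemistry. It sets out from 18: Dess–Martin periodinane (NaHCO3, CH2Cl2) oxidises the lactol to the keto‑lactone 19, this time isolated. Luche reduction (NaBH4, CeCl3·7H2O, MeOH, −78 °C) then delivers hydride anti to the C6 branch and comes back to the route at 20. This is the established lactol oxidation / 1,2‑reduction sequel to an Achmatowicz reaction.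

**Step 6.** The risks are that 2‑furylzinc transfer under amino‑alcohol catalysis is less well documented than aryl transfer, and that the zinc Lewis acid meets an epoxide. The fallback sets out from 12 and 13: plain 2‑furyllithium (THF, −78 °C) adds without useful control to give the C1‑epimeric mixture of 5‑[(2S,3S)‑2,3‑dimethyloxiran‑2‑yl]‑1‑(furan‑2‑yl)‑2,4‑dimethylpentan‑1‑ol F1. MnO2 (CH2Cl2) oxidises this to (2S,4R)‑5‑[(2S,3S)‑2,3‑dimethyloxiran‑2‑yl]‑1‑(furan‑2‑yl)‑2,4‑dimethylpentan‑1‑one F2. Noyori transfer hydrogenation (RuCl(p‑cymene)[(R,R)‑TsDPEN], HCO2Na, CTAB, H2O/CH2Cl2) then sets C1 by catalyst control and comes back to the route at 16.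

**Step 12.** The risks are a moderate yield, alcohol/aldehyde mixtures and silyl ether loss in hot selenous acid. The fallback builds the enal by metathesis instead of C–H oxidation and sets out from 21: Rh/(S)‑BINAP‑catalysed 1,4‑addition of potassium vinyltrifluoroborate gives (S)‑4‑vinyldihydrofuran‑2(3H)‑one F3. LiAlH4 gives (S)‑2‑vinylbutane‑1,4‑diol F4, and TBSCl/imidazole gives (S)‑1,4‑bis[(tert‑butyldimethylsilyl)oxy]‑2‑vinylbutane F5. Cross‑metathesis with methacrolein (Hoveyda–Grubbs II, CH2Cl2, 40 °C) forms the E‑2‑methyl‑enal and comes back to the route at 26.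

## Further compounds

F1 | step 6 | C1‑epimeric mixture of (2S,4R)‑5‑[(2S,3S)‑2,3‑dimethyloxiran‑2‑yl]‑1‑(furan‑2‑yl)‑2,4‑dimethylpentan‑1‑ol | OC(c1ccco1)[C@@H](C)C[C@@H](C)C[C@]1(C)O[C@H]1C
F2 | step 6 | (2S,4R)‑5‑[(2S,3S)‑2,3‑dimethyloxiran‑2‑yl]‑1‑(furan‑2‑yl)‑2,4‑dimethylpentan‑1‑one | O=C(c1ccco1)[C@@H](C)C[C@@H](C)C[C@]1(C)O[C@H]1C
F0 | step 8 | none | none
F3 | step 12 | (S)‑4‑vinyldihydrofuran‑2(3H)‑one | C=C[C@@H]1CC(=O)OC1
F4 | step 12 | (S)‑2‑vinylbutane‑1,4‑diol | C=C[C@@H](CO)CCO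
F5 | step 12 | (S)‑1,4‑bis[(tert‑butyldimethylsilyl)oxy]‑2‑vinylbutane | C=C[C@@H](CO[Si](C)(C)C(C)(C)C)CCO[Si](C)(C)C(C)(C)C
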